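Assumption: the SMILES is read as 1,3-cis in the ring (both ring centres S), R at the tertiary carbinol and E at the side-chain alkene.

## Retrosynthetic overview

1. The two isobutyrates and the free ring hydroxyl come last: bis-acylation of a triol mono-silyl ether with two equivalents of isobutyryl chloride, then desilylation.
2. The (R)-tertiary allylic alcohol and the E-alkene come from a Sharpless epoxy alcohol by selenide opening and selenoxide elimination.
3. The (E)-2-methylallylic alcohol comes from the key intermolecular aldol of a ring-bearing aldehyde with ethyl propanoate, followed by dehydration and reduction.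
4. The ring CH2O comes from the ring methyl (directed epoxidation, epoxide to exo-methylene alcohol, allylic transposition); the aldehyde chain comes from allylic chlorination of the isopropenyl group and a malonate extension.
5. No ring is formed: the cyclohexene is the ring of (S)-(+)-carvone, which supplies the ring CH centre; the carbinol centre comes from a cis-selective hydride reduction.

Abbreviations: TBS = tert-butyldimethylsilyl, PMB = 4-methoxybenzyl, Ms = methanesulfonyl.

## Route

Step 1
Reactants: 1 (S)-(+)-carvone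
Product: 2 (5S)-5-(3-chloroprop-1-en-2-yl)-2-methylcyclohex-2-en-1-one
Conditions: Ca(OCl)2, CO2 (dry ice), CH2Cl2/H2O, 0 °C
Reagents that add atoms: calcium hypochlorite [Ca+2].[O-]Cl.[O-]Cl
Why: Ene-type allylic chlorination by HOCl made in the flask occurs only at the electron-rich isopropenyl alkene (the enone alkene is deactivated) and shifts that double bond to give the 2-substituted allyl chloride, leaving the ring stereocentre untouched.

Step 2
Reactants: 2 chloro enone; 3 dimethyl malonate
Product: 5 dimethyl 2-{2-[(1S)-4-methyl-5-oxocyclohex-3-en-1-yl]prop-2-en-1-yl}propanedioate, via sodium dimethyl malonate 4 (not isolated)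
Conditions: NaH, NaI (cat.), THF/DMF, 0 °C → rt
Reagents that add atoms: none
Why: Malonate alkylation (SN2 at a primary allylic chloride, iodide-assisted) outruns Michael addition to the hindered α-methyl enone, and SN2 or SN2′ attack on the symmetrical 2-substituted allyl unit gives the same product.

Step 3
Reactants: 5 malonate
Product: 6 methyl 4-[(1S)-4-methyl-5-oxocyclohex-3-en-1-yl]pent-4-enoate
Conditions: LiCl, H2O, DMSO, 150 °C
Reagents that add atoms: none
Why: Krapcho dealkoxycarbonylation removes one ester under neutral conditions that the enone and the 1,1-disubstituted alkene tolerate.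

Step 4
Reactants: 6 keto ester
Product: 7 (1S,5S)-5-(5-hydroxypent-1-en-2-yl)-2-methylcyclohex-2-en-1-ol
Conditions: LiAlH4, THF, −78 → 0 °C
Reagents that add atoms: none
Why: Hydride 1,2-reduction of the enone proceeds by axial attack on the half-chair with the side chain equatorial, giving the cis allylic alcohol as in the carvone to cis-carveol reduction, and the ester is reduced to the primary alcohol on warming.

Step 5
Reactants: 7 diol
Product: 8 (1S,2S,4R,6R)-4-(5-hydroxypent-1-en-2-yl)-1-methyl-7-oxabicyclo[4.1.0]heptan-2-ol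
Conditions: VO(acac)2 (2 mol %), t-BuOOH (1.1 equiv), CH2Cl2, 0 °C → rt
Reagents that add atoms: tert-butyl hydroperoxide CC(C)(C)OO
Why: Hydroxyl-directed vanadium-catalysed epoxidation oxidises the allylic-alcohol alkene far faster than the remote exo-methylene and delivers oxygen syn to the ring OH; the two new centres are erased again in steps 7 and 8.

Step 6
Reactants: 8 epoxy diol
Product: 9 bis-TBS ether of 8
Conditions: TBSCl, imidazole, DMAP (cat.), DMF, rt → 40 °C
Reagents that add atoms: tert-butyldimethylsilyl chloride CC(C)(C)[Si](C)(C)Cl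
Why: Silylation of both hydroxyls, which keeps the ring oxygen distinguishable from the hydroxyl unveiled in step 7; the free cis,cis-2-methylene-1,3-diol would be meso-like and the ring chirality would be lost.

Step 7
Reactants: 9 bis-TBS epoxide
Product: 10 (1R,3S,5S)-3-(TBSO)-5-[5-(TBSO)pent-1-en-2-yl]-2-methylidenecyclohexan-1-ol
Conditions: Et2AlCl, lithium 2,2,6,6-tetramethylpiperidide (from TMPH, n-BuLi), toluene, 0 °C
Reagents that add atoms: none
Why: Yamamoto epoxide to allylic alcohol isomerisation, in which the aluminium amide binds the epoxide oxygen and removes by syn elimination a proton from the methyl on the fully substituted carbon, so the tertiary C–O bond breaks and the exocyclic methylene secondary alcohol results.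

Step 8
Reactants: 10 exo-methylene alcohol
Product: 12 tert-butyl{[(1S,5S)-2-(bromomethyl)-5-[5-(TBSO)pent-1-en-2-yl]cyclohex-2-en-1-yl]oxy}dimethylsilane, via allylic mesylate 11 (not isolated)
Conditions: MsCl, Et3N, THF, −40 °C; then LiBr, −40 °C → rt
Reagents that add atoms: lithium bromide [Li+].[Br-]
Why: Mesylation then bromide substitution with allylic transposition (SN2′ at the unhindered methylene terminus, with bromide-mediated equilibration of any secondary bromide) gives the thermodynamically preferred primary allylic bromide with the trisubstituted ring alkene, the silyloxy carbon keeping its configuration.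

Step 9
Reactants: 12 allylic bromide
Product: 13 tert-butyl{[(1S,5S)-2-{[(4-methoxybenzyl)oxy]methyl}-5-[5-(TBSO)pent-1-en-2-yl]cyclohex-2-en-1-yl]oxy}dimethylsilane
Conditions: 4-methoxybenzyl alcohol, NaH, Bu4NI (cat.), THF, 0 °C → rt
Reagents that add atoms: 4-methoxybenzyl alcohol COc1ccc(CO)cc1
Why: Williamson ether synthesis (SN2 at the primary allylic bromide) installs an ether that survives the hydride, enolate and epoxidation steps and is removable oxidatively.

Step 10
Reactants: 13 PMB ether
Product: 14 4-[(1S,5S)-5-(TBSO)-4-{[(4-methoxybenzyl)oxy]methyl}cyclohex-3-en-1-yl]pent-4-en-1-ol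
Conditions: HF·pyridine, pyridine, THF, 0 °C
Reagents that add atoms: none
Why: Selective desilylation, the unhindered primary TBS ether being cleaved much faster by buffered HF·pyridine than the hindered secondary allylic one.

Step 11
Reactants: 14 primary alcohol
Product: 15 4-[(1S,5S)-5-(TBSO)-4-{[(4-methoxybenzyl)oxy]methyl}cyclohex-3-en-1-yl]pent-4-enal
Conditions: Dess–Martin periodinane, CH2Cl2, 0 °C → rt
Reagents that add atoms: none
Why: Dess–Martin oxidation gives the γ,δ-unsaturated aldehyde under near-neutral conditions without touching the silyl and PMB ethers or the alkenes.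

Step 12
Reactants: 15 aldehyde; 16 ethyl propanoate
Product: 18 ethyl 3-hydroxy-2-methyl-6-[(1S,5S)-5-(TBSO)-4-(PMBOCH2)cyclohex-3-en-1-yl]hept-6-enoate, via lithium enolate of ethyl propanoate 17 (not isolated)
Conditions: LiN(i-Pr)2 (from i-Pr2NH, n-BuLi), THF, −78 °C; then 15, −78 °C
Reagents that add atoms: none
Why: Intermolecular aldol addition of the lithium ester enolate to the aldehyde forms the C–C bond of the future trisubstituted alkene; the two new centres form as a mixture that the dehydration in step 13 erases.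

Step 13
Reactants: 18 aldol adduct
Product: 20 ethyl (2E)-2-methyl-6-[(1S,5S)-5-(TBSO)-4-(PMBOCH2)cyclohex-3-en-1-yl]hepta-2,6-dienoate, via β-mesyloxy ester 19 (not isolated)
Conditions: MsCl, Et3N, CH2Cl2, 0 °C; then DBU, rt
Reagents that add atoms: none
Why: Mesylation and DBU-promoted E1cB elimination complete the aldol condensation, the reversible carbanion pathway funnelling both diastereomers to the more stable E-enoate with the ester trans to the chain.

Step 14
Reactants: 20 E-enoate
Product: 21 (2E)-2-methyl-6-[(1S,5S)-5-(TBSO)-4-(PMBOCH2)cyclohex-3-en-1-yl]hepta-2,6-dien-1-ol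
Conditions: i-Bu2AlH, CH2Cl2, −78 °C
Reagents that add atoms: none
Why: 1,2-Reduction of the unsaturated ester by the aluminium hydride gives the E allylic alcohol, the substrate class for which asymmetric epoxidation is most dependable.

Step 15
Reactants: 21 allylic alcohol
Product: 22 [(2S,3S)-3-{3-[(1S,5S)-5-(TBSO)-4-(PMBOCH2)cyclohex-3-en-1-yl]but-3-en-1-yl}-2-methyloxiran-2-yl]methanol
Conditions: Ti(Oi-Pr)4 (10 mol %), L-(+)-diethyl tartrate (12 mol %), t-BuOOH, 4 Å molecular sieves, CH2Cl2, −20 °C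
Reagents that add atoms: tert-butyl hydroperoxide CC(C)(C)OO
Why: Sharpless asymmetric epoxidation, in which the titanium–L-(+)-tartrate catalyst epoxidises the only free allylic alcohol on the face giving the (2S,3S)-epoxy alcohol (reagent control, as for other E-2-methylalk-2-en-1-ols), fixing the configuration of the future tertiary carbinol.

Step 16
Reactants: 22 epoxy alcohol
Product: 25 (2R,3E)-2-methyl-6-[(1S,5S)-5-(TBSO)-4-(PMBOCH2)cyclohex-3-en-1-yl]hepta-3,6-diene-1,2-diol, via hydroxy selenide 23 (not isolated), via selenoxide 24 (not isolated)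
Conditions: (PhSe)2, NaBH4, EtOH, rt → 50 °C; then THF, pyridine, 30% H2O2, 0 °C → rt
Reagents that add atoms: none
Why: Sharpless–Lauer epoxide to allylic alcohol transposition, where PhSe− opens the epoxide by SN2 at the less hindered CH carbon so the quaternary C–O bond keeps its configuration (called R only through a change of CIP ranks), and selenoxide syn elimination can only run toward the chain CH2 and gives the E-alkene.

Step 17
Reactants: 25 PMB-protected diol
Product: 26 (2R,3E)-6-[(1S,5S)-5-(TBSO)-4-(hydroxymethyl)cyclohex-3-en-1-yl]-2-methylhepta-3,6-diene-1,2-diol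
Conditions: DDQ, CH2Cl2/pH 7 buffer, 0 °C
Reagents that add atoms: none
Why: Oxidative PMB cleavage (hydride abstraction from the electron-rich benzylic position, then hydrolysis) frees the ring primary alcohol while the silyl ether stays.

Step 18
Reactants: 26 triol; 27 2-methylpropanoyl chloride
Product: 28 {(4S,6S)-6-(TBSO)-4-[(4E,6R)-6-hydroxy-6-methyl-7-(2-methylpropanoyloxy)hepta-1,4-dien-2-yl]cyclohex-1-en-1-yl}methyl 2-methylpropanoate
Conditions: 27 (2.3 equiv in all), pyridine, CH2Cl2, −20 → 0 °C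
Reagents that add atoms: 2-methylpropanoyl chloride (second equivalent) CC(C)C(Cl)=O
Why: Double acylation with two equivalents of the acid chloride esterifies both primary hydroxyls (one equivalent each), while the tertiary allylic hydroxyl does not react at 0 °C without an acyl-transfer catalyst and the ring secondary oxygen is still silylated.

Step 19
Reactants: 28 silyl ether
Product: 29 {(4S,6S)-6-hydroxy-4-[(4E,6R)-6-hydroxy-6-methyl-7-(2-methylpropanoyloxy)hepta-1,4-dien-2-yl]cyclohex-1-en-1-yl}methyl 2-methylpropanoate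
Conditions: HF·pyridine, pyridine, THF, 0 °C → rt
Reagents that add atoms: none
Why: Fluoride desilylation under buffered, slightly acidic conditions removes the secondary TBS ether without the basic conditions that would cause acyl migration from the neighbouring primary ester.

## Compound list

1 | (S)-(+)-carvone, (5S)-2-methyl-5-(prop-1-en-2-yl)cyclohex-2-en-1-one | C=C(C)[C@H]1CC=C(C)C(=O)C1 | starting material
2 | (5S)-5-(3-chloroprop-1-en-2-yl)-2-methylcyclohex-2-en-1-one | C=C(CCl)[C@H]1CC=C(C)C(=O)C1 | intermediate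
3 | dimethyl malonate | COC(=O)CC(=O)OC | starting material
4 | sodium dimethyl malonate (sodium enolate of 3) | [Na+].COC(=O)[CH-]C(=O)OC | intermediate
5 | dimethyl 2-{2-[(1S)-4-methyl-5-oxocyclohex-3-en-1-yl]prop-2-en-1-yl}propanedioate | C=C(CC(C(=O)OC)C(=O)OC)[C@H]1CC=C(C)C(=O)C1 | intermediate
6 | methyl 4-[(1S)-4-methyl-5-oxocyclohex-3-en-1-yl]pent-4-enoate | C=C(CCC(=O)OC)[C@H]1CC=C(C)C(=O)C1 | intermediate
7 | (1S,5S)-5-(5-hydroxypent-1-en-2-yl)-2-methylcyclohex-2-en-1-ol (OH and side chain cis) | C=C(CCCO)[C@H]1CC=C(C)[C@@H](O)C1 | intermediate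
8 | (1S,2S,4R,6R)-4-(5-hydroxypent-1-en-2-yl)-1-methyl-7-oxabicyclo[4.1.0]heptan-2-ol (epoxide O, ring OH and side chain all cis) | C=C(CCCO)[C@H]1C[C@H]2O[C@@]2(C)[C@@H](O)C1 | intermediate
9 | bis-TBS ether of 8 (both hydroxyls silylated, stereocentres unchanged) | C=C(CCCO[Si](C)(C)C(C)(C)C)[C@H]1C[C@H]2O[C@@]2(C)[C@@H](O[Si](C)(C)C(C)(C)C)C1 | intermediate
10 | (1R,3S,5S)-3-(TBSO)-5-[5-(TBSO)pent-1-en-2-yl]-2-methylidenecyclohexan-1-ol (OH, OTBS and side chain all cis) | C=C(CCCO[Si](C)(C)C(C)(C)C)[C@H]1C[C@@H](O)C(=C)[C@@H](O[Si](C)(C)C(C)(C)C)C1 | intermediate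
11 | methanesulfonate of 10 | C=C(CCCO[Si](C)(C)C(C)(C)C)[C@H]1C[C@@H](OS(C)(=O)=O)C(=C)[C@@H](O[Si](C)(C)C(C)(C)C)C1 | intermediate
12 | tert-butyl{[(1S,5S)-2-(bromomethyl)-5-[5-(TBSO)pent-1-en-2-yl]cyclohex-2-en-1-yl]oxy}dimethylsilane | C=C(CCCO[Si](C)(C)C(C)(C)C)[C@H]1CC=C(CBr)[C@@H](O[Si](C)(C)C(C)(C)C)C1 | intermediate
13 | tert-butyl{[(1S,5S)-2-{[(4-methoxybenzyl)oxy]methyl}-5-[5-(TBSO)pent-1-en-2-yl]cyclohex-2-en-1-yl]oxy}dimethylsilane | C=C(CCCO[Si](C)(C)C(C)(C)C)[C@H]1CC=C(COCc2ccc(OC)cc2)[C@@H](O[Si](C)(C)C(C)(C)C)C1 | intermediate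
14 | 4-[(1S,5S)-5-(TBSO)-4-{[(4-methoxybenzyl)oxy]methyl}cyclohex-3-en-1-yl]pent-4-en-1-ol | C=C(CCCO)[C@H]1CC=C(COCc2ccc(OC)cc2)[C@@H](O[Si](C)(C)C(C)(C)C)C1 | intermediate
15 | 4-[(1S,5S)-5-(TBSO)-4-{[(4-methoxybenzyl)oxy]methyl}cyclohex-3-en-1-yl]pent-4-enal | C=C(CCC=O)[C@H]1CC=C(COCc2ccc(OC)cc2)[C@@H](O[Si](C)(C)C(C)(C)C)C1 | intermediate
16 | ethyl propanoate | CCC(=O)OCC | starting material
17 | lithium enolate of ethyl propanoate | [Li+].CC=C([O-])OCC | intermediate
18 | ethyl 3-hydroxy-2-methyl-6-[(1S,5S)-5-(TBSO)-4-(PMBOCH2)cyclohex-3-en-1-yl]hept-6-enoate (mixture at C2 and C3) | C=C(CCC(O)C(C)C(=O)OCC)[C@H]1CC=C(COCc2ccc(OC)cc2)[C@@H](O[Si](C)(C)C(C)(C)C)C1 | intermediate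
19 | 3-methanesulfonate of 18 | C=C(CCC(OS(C)(=O)=O)C(C)C(=O)OCC)[C@H]1CC=C(COCc2ccc(OC)cc2)[C@@H](O[Si](C)(C)C(C)(C)C)C1 | intermediate
20 | ethyl (2E)-2-methyl-6-[(1S,5S)-5-(TBSO)-4-(PMBOCH2)cyclohex-3-en-1-yl]hepta-2,6-dienoate | C=C(CC/C=C(\C)C(=O)OCC)[C@H]1CC=C(COCc2ccc(OC)cc2)[C@@H](O[Si](C)(C)C(C)(C)C)C1 | intermediate
21 | (2E)-2-methyl-6-[(1S,5S)-5-(TBSO)-4-(PMBOCH2)cyclohex-3-en-1-yl]hepta-2,6-dien-1-ol | C=C(CC/C=C(\C)CO)[C@H]1CC=C(COCc2ccc(OC)cc2)[C@@H](O[Si](C)(C)C(C)(C)C)C1 | intermediate
22 | [(2S,3S)-3-{3-[(1S,5S)-5-(TBSO)-4-(PMBOCH2)cyclohex-3-en-1-yl]but-3-en-1-yl}-2-methyloxiran-2-yl]methanol | C=C(CC[C@@H]2O[C@@]2(C)CO)[C@H]1CC=C(COCc3ccc(OC)cc3)[C@@H](O[Si](C)(C)C(C)(C)C)C1 | intermediate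
23 | (2S,3R)-2-methyl-3-(phenylselanyl)-6-[(1S,5S)-5-(TBSO)-4-(PMBOCH2)cyclohex-3-en-1-yl]hept-6-ene-1,2-diol | C=C(CC[C@@H]([Se]c2ccccc2)[C@@](C)(O)CO)[C@H]1CC=C(COCc3ccc(OC)cc3)[C@@H](O[Si](C)(C)C(C)(C)C)C1 | intermediate
24 | Se-oxide of 23 (both epimers at selenium) | C=C(CC[C@@H]([Se](=O)c2ccccc2)[C@@](C)(O)CO)[C@H]1CC=C(COCc3ccc(OC)cc3)[C@@H](O[Si](C)(C)C(C)(C)C)C1 | intermediate
25 | (2R,3E)-2-methyl-6-[(1S,5S)-5-(TBSO)-4-(PMBOCH2)cyclohex-3-en-1-yl]hepta-3,6-diene-1,2-diol | C=C(C/C=C/[C@@](C)(O)CO)[C@H]1CC=C(COCc2ccc(OC)cc2)[C@@H](O[Si](C)(C)C(C)(C)C)C1 | intermediate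
26 | (2R,3E)-6-[(1S,5S)-5-(TBSO)-4-(hydroxymethyl)cyclohex-3-en-1-yl]-2-methylhepta-3,6-diene-1,2-diol | C=C(C/C=C/[C@@](C)(O)CO)[C@H]1CC=C(CO)[C@@H](O[Si](C)(C)C(C)(C)C)C1 | intermediate
27 | 2-methylpropanoyl chloride (isobutyryl chloride) | CC(C)C(Cl)=O | starting material
28 | {(4S,6S)-6-(TBSO)-4-[(4E,6R)-6-hydroxy-6-methyl-7-(2-methylpropanoyloxy)hepta-1,4-dien-2-yl]cyclohex-1-en-1-yl}methyl 2-methylpropanoate | C=C(C/C=C/[C@@](C)(O)COC(=O)C(C)C)[C@H]1CC=C(COC(=O)C(C)C)[C@@H](O[Si](C)(C)C(C)(C)C)C1 | intermediate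
29 | {(4S,6S)-6-hydroxy-4-[(4E,6R)-6-hydroxy-6-methyl-7-(2-methylpropanoyloxy)hepta-1,4-dien-2-yl]cyclohex-1-en-1-yl}methyl 2-methylpropanoate (CNP0599657.1) | C=C(C/C=C/[C@@](C)(O)COC(=O)C(C)C)[C@H]1CC=C(COC(=O)C(C)C)[C@@H](O)C1 | target

## Step count and weak points

Total step count: 19. Longest linear sequence: 19 steps (1 to 29); the small partners 3, 16 and 27 are used as bought.

The three steps most likely to fail are steps 7, 8 and 17.

Step 7 is the weakest. The epoxide of 9 sits on the ring face that also carries the silyloxy group and the side chain, so the bulky aluminium amide may react slowly or open the epoxide toward the ring CH2. Any base-induced 1,3-silyl shift in 10 would also erode the ring configuration. The fallback sets out from 9 and activates the epoxide with a small electrophile instead of a base: TMSOTf and 2,6-lutidine in toluene at −78 °C, then DBU at rt (Noyori isomerisation), give the allylic trimethylsilyl ether F1. Citric acid in MeOH at 0 °C then removes only the trimethylsilyl group, and the route is rejoined at 10.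

Step 8 may give elimination or mixtures of secondary and primary halides. The fallback sets out from 10 and moves the oxygen itself rather than passing through a halide. Catalytic Ph3SiOReO3 in Et2O at 0 °C equilibrates the allylic alcohol by a [3,3] perrhenate shift to the more stable primary allylic alcohol F2, which has the trisubstituted ring alkene. F2 is etherified with 4-methoxybenzyl 2,2,2-trichloroacetimidate and catalytic Sc(OTf)3 in toluene at 0 °C, and the route is rejoined at 13 without bromide 12.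

Step 17 exposes the doubly allylic CH2 of the skipped diene and the tertiary allylic diol of 25 to DDQ. The fallback sets out from 22 and changes the order so that DDQ never meets the diene. DDQ in CH2Cl2/pH 7 buffer at 0 °C first gives the epoxy diol F3. This is opened with (PhSe)2 and NaBH4 in EtOH to the hydroxy selenide F4, which is oxidised with H2O2 and pyridine in THF to the selenoxide F5 and eliminated in the same flask. The route is rejoined at 26.

Further compounds

F1 | step 7 | trimethylsilyl ether of 10 | C=C(CCCO[Si](C)(C)C(C)(C)C)[C@H]1C[C@@H](O[Si](C)(C)C)C(=C)[C@@H](O[Si](C)(C)C(C)(C)C)C1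
F2 | step 8 | {(4S,6S)-6-(TBSO)-4-[5-(TBSO)pent-1-en-2-yl]cyclohex-1-en-1-yl}methanol | C=C(CCCO[Si](C)(C)C(C)(C)C)[C@H]1CC=C(CO)[C@@H](O[Si](C)(C)C(C)(C)C)C1
F3 | step 17 | [(2S,3S)-3-{3-[(1S,5S)-5-(TBSO)-4-(hydroxymethyl)cyclohex-3-en-1-yl]but-3-en-1-yl}-2-methyloxiran-2-yl]methanol | C=C(CC[C@@H]2O[C@@]2(C)CO)[C@H]1CC=C(CO)[C@@H](O[Si](C)(C)C(C)(C)C)C1
F4 | step 17 | (2S,3R)-6-[(1S,5S)-5-(TBSO)-4-(hydroxymethyl)cyclohex-3-en-1-yl]-2-methyl-3-(phenylselanyl)hept-6-ene-1,2-diol | C=C(CC[C@@H]([Se]c2ccccc2)[C@@](C)(O)CO)[C@H]1CC=C(CO)[C@@H](O[Si](C)(C)C(C)(C)C)C1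
F5 | step 17 | Se-oxide of F4 | C=C(CC[C@@H]([Se](=O)c2ccccc2)[C@@](C)(O)CO)[C@H]1CC=C(CO)[C@@H](O[Si](C)(C)C(C)(C)C)C1
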